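The synthesis rests on cutting the γ-lactone at its alkyl C–O bond (ring oxygen to C6; germacranolide numbering, listed below). The key step closes this ring by intramolecular SN2 attack of the C12 carboxylate on a C6 mesylate, with inversion. It exploits two features of the lactone ring O–C6–C7–C11–C12: the carboxyl oxygen lies γ to C6 (5-exo-tet), and H6/H7 are trans, which is the C6-epimer of what a syn-selective indium Barbier allylation delivers. The precursor is therefore the open-chain 6,7-syn mesyloxy α-methylene ester made from (S)-citronellal and a glyceraldehyde-derived 2-(bromomethyl)acrylate. The ten-membered carbocycle is closed last by a Nozaki–Hiyama–Kishi coupling at C9–C10.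

Key step: step 5

Numbering: ring carbons C1–C10 (C1=C10 alkene, C4 bears the methyl group, C6 the lactone oxygen, C7 is the ring-fusion CH, C8 bears the 3-methylbutanoate, C9 the hydroxyl), C11=C13 exocyclic alkene, C12 lactone carbonyl, C14 methyl ester carbon.

Assumption: the (S)-configured sulfonamide ligand of step 13 is taken to be the antipode matched to the 9S carbinol; if the sense proves opposite, its enantiomer is used.

Step 1
Reactants: 1 (R)-glyceraldehyde acetonide; 2 methyl acrylate
Product: 3 Morita–Baylis–Hillman alcohol (both C7 carbinol epimers)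
Conditions: DABCO (0.5 equiv), 1,4-dioxane/H2O (1:1), rt
Reagents that add atoms: none
Why: Morita–Baylis–Hillman reaction, in which DABCO adds to the acrylate and the zwitterionic enolate attacks the aldehyde; the carbinol configuration is erased in step 2 and the dioxolane stereocentre (future C8) is not touched.

Step 2
Reactants: 3 Morita–Baylis–Hillman alcohol
Product: 4 (Z)-allylic bromide
Conditions: NBS, Me2S, CH2Cl2, 0 °C → rt
Reagents that add atoms: N-bromosuccinimide, O=C1CCC(=O)N1Br
Why: Corey–Kim-type activation of the allylic alcohol followed by SN2′ delivery of bromide (allylic transposition) under essentially neutral conditions that spare the acetonide should give the preferred (2Z)-2-(bromomethyl)alkenoate, with the dioxolanyl group trans to the ester.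

Step 3
Reactants: 4 (Z)-allylic bromide; 5 (S)-citronellal
Product: 6 6,7-syn hydroxy ester
Conditions: In powder, THF/H2O (1:1), rt
Reagents that add atoms: none
Why: Indium-mediated Barbier allylation in aqueous THF (water tempers the Lewis acidity of the indium salts, so carbonyl-ene cyclisation of citronellal should not compete), in which γ-attack through a six-membered chair transition state with the (Z)-γ-substituent pseudoaxial should give the 6,7-syn carbinol, while bond formation anti to the C8–C9 bond of the allylic stereocentre (C8–H in the allyl plane to relieve allylic 1,3-strain, dioxolane oxygen outside) should set C7 as required relative to C8; the C4 methyl centre comes unchanged from citronellal.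

Step 4
Reactants: 6 6,7-syn hydroxy ester
Product: 7 C6 mesylate
Conditions: MsCl, Et3N, CH2Cl2, 0 °C
Reagents that add atoms: methanesulfonyl chloride, CS(=O)(=O)Cl
Why: Sulfonylation at oxygen turns the C6 hydroxyl into a leaving group; no bond to C6 is broken, so its configuration is retained.

Step 5
Reactants: 7 C6 mesylate
Product: 9 trans-lactone acetonide, via lithium carboxylate mesylate 8 (not isolated)
Conditions: LiOH·H2O, THF/H2O (3:1), 0 °C → 40 °C
Reagents that add atoms: lithium hydroxide, [Li+].[OH-]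
Why: Hydroxide saponifies the only carboxylic ester present to the lithium carboxylate 8, whose oxygen attacks C6 from the face opposite to the departing mesylate in an intramolecular SN2 displacement that forms the O–C6 bond of the α-methylene-γ-butyrolactone. The closest known reaction type is the lactonisation of γ-sulfonyloxy carboxylates by O-alkylation, the standard way to invert the carbinol centre of a γ-lactone. The ring closes in the 5-exo-tet mode. The only stereocentre affected is C6, set by stereospecific inversion of the 6,7-syn adduct, so that H6 and H7 become trans across the ring fusion while C7, C8 and C4 are untouched. The step needs substitution to win over E2 elimination towards the 2-carboxy-1,3-diene and over attack of hydroxide on the mesylate; the high effective molarity of the γ-carboxylate, its low basicity and the mild temperature should secure this.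

Step 6
Reactants: 9 trans-lactone acetonide
Product: 10 lactone aldehyde
Conditions: O3, pyridine (cat.), Sudan Red 7B, CH2Cl2/MeOH, −78 °C; then Me2S, −78 °C → rt
Reagents that add atoms: ozone, [O-][O+]=O
Why: Ozonolysis with reductive work-up; the electron-rich trisubstituted alkene is cleaved far faster than the conjugated, electron-poor exocyclic methylene, and the indicator dye marks the end point before the latter is attacked.

Step 7
Reactants: 10 lactone aldehyde; 11 methyl (triphenylphosphoranylidene)acetate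
Product: 13 (Z)-α-iodo enoate, via iodo ylide 12 (not isolated)
Conditions: 11, NIS, CH2Cl2, −20 °C; then 10, −20 °C → rt
Reagents that add atoms: N-iodosuccinimide, O=C1CCC(=O)N1I
Why: Wittig olefination with the stabilised α-iodo ylide 12, made in the flask by iodination of 11, should place the alkyl chain trans to the ester and so give the (Z)-α-iodo enoate needed for a ring-cis C1=C10 alkene.

Step 8
Reactants: 13 (Z)-α-iodo enoate
Product: 14 diol
Conditions: AcOH/H2O/THF (3:1:1), 40 °C
Reagents that add atoms: none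
Why: Acid-catalysed hydrolysis of the terminal acetonide under mild, base-free conditions that leave the lactone, the vinyl iodide and C8 untouched and give O8 no base-catalysed path to translactonisation.

Step 9
Reactants: 14 diol
Product: 15 primary triethylsilyl ether
Conditions: Et3SiCl, imidazole, CH2Cl2, −40 °C
Reagents that add atoms: chlorotriethylsilane, CC[Si](Cl)(CC)CC
Why: Sterically controlled silylation; the primary C9 hydroxyl reacts much faster than the hindered secondary C8 hydroxyl at low temperature.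

Step 10
Reactants: 15 primary triethylsilyl ether
Product: 16 C8 3-methylbutanoate
Conditions: (iPrCH2CO)2O, DMAP (cat.), pyridine, CH2Cl2, 0 °C → rt
Reagents that add atoms: 3-methylbutanoic anhydride, CC(C)CC(=O)OC(=O)CC(C)C
Why: DMAP-catalysed acylation of the free secondary hydroxyl installs the ester with retention at C8.

Step 11
Reactants: 16 C8 3-methylbutanoate
Product: 17 primary alcohol
Conditions: HF·pyridine, pyridine, THF, 0 °C
Reagents that add atoms: none
Why: Fluoride cleavage of the primary silyl ether under buffered, weakly acidic conditions, chosen because base would promote 1,2-acyl migration from O8 to O9.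

Step 12
Reactants: 17 primary alcohol
Product: 18 α-acyloxy aldehyde
Conditions: Dess–Martin periodinane, CH2Cl2, 0 °C → rt
Reagents that add atoms: none
Why: Dess–Martin oxidation under neutral conditions should give the α-acyloxy aldehyde without epimerisation at C8; it is used at once.

Step 13
Reactants: 18 α-acyloxy aldehyde
Product: 19 target CNP0544142.1
Conditions: CrCl2, (S)-N-[2-(4-isopropyl-4,5-dihydro-1,3-oxazol-2-yl)-6-methylphenyl]methanesulfonamide, Et3N, NiCl2(2,9-dimethyl-1,10-phenanthroline) (cat.), THF, rt, slow addition to 2 mM; aqueous work-up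
Reagents that add atoms: none
Why: Intramolecular Nozaki–Hiyama–Kishi reaction, in which zerovalent nickel inserts into the C–I bond, the alkenyl group passes to trivalent chromium with retention of alkene geometry and adds to the aldehyde under high dilution to close the ten-membered ring at C9–C10; the chiral sulfonamide ligand on chromium is relied on to deliver the 9S carbinol against the open 1,2-induction preference of the α-acyloxy aldehyde.

Compound list
1 | (R)-2,2-dimethyl-1,3-dioxolane-4-carbaldehyde ((R)-glyceraldehyde acetonide) | O=C[C@H]1COC(C)(C)O1 | starting material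
2 | methyl acrylate | C=CC(=O)OC | starting material
3 | methyl 2-{[(4R)-2,2-dimethyl-1,3-dioxolan-4-yl](hydroxy)methyl}prop-2-enoate, both carbinol epimers | C=C(C(=O)OC)C(O)[C@H]1COC(C)(C)O1 | intermediate
4 | methyl (2Z)-2-(bromomethyl)-3-[(4S)-2,2-dimethyl-1,3-dioxolan-4-yl]prop-2-enoate | BrC/C(C(=O)OC)=C\[C@H]1COC(C)(C)O1 | intermediate
5 | (S)-citronellal, (3S)-3,7-dimethyloct-6-enal | O=CC[C@@H](C)CCC=C(C)C | starting material
6 | methyl (3S,4S,6S)-3-[(4S)-2,2-dimethyl-1,3-dioxolan-4-yl]-4-hydroxy-6,10-dimethyl-2-methylideneundec-9-enoate (6,7-syn) | C=C(C(=O)OC)[C@@H]([C@@H](O)C[C@@H](C)CCC=C(C)C)[C@H]1COC(C)(C)O1 | intermediate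
7 | methyl (3R,4S,6S)-3-[(4S)-2,2-dimethyl-1,3-dioxolan-4-yl]-4-(methanesulfonyloxy)-6,10-dimethyl-2-methylideneundec-9-enoate | C=C(C(=O)OC)[C@@H]([C@@H](OS(C)(=O)=O)C[C@@H](C)CCC=C(C)C)[C@H]1COC(C)(C)O1 | intermediate
8 | lithium (3R,4S,6S)-3-[(4S)-2,2-dimethyl-1,3-dioxolan-4-yl]-4-(methanesulfonyloxy)-6,10-dimethyl-2-methylideneundec-9-enoate | C=C(C(=O)[O-])[C@@H]([C@@H](OS(C)(=O)=O)C[C@@H](C)CCC=C(C)C)[C@H]1COC(C)(C)O1.[Li+] | intermediate (not isolated)
9 | (4S,5R)-4-[(4S)-2,2-dimethyl-1,3-dioxolan-4-yl]-5-[(2S)-2,6-dimethylhept-5-en-1-yl]-3-methylideneoxolan-2-one (trans-lactone) | C=C1C(=O)O[C@H](C[C@@H](C)CCC=C(C)C)[C@H]1[C@H]2COC(C)(C)O2 | intermediate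
10 | (4S)-5-[(2R,3S)-3-[(4S)-2,2-dimethyl-1,3-dioxolan-4-yl]-4-methylidene-5-oxooxolan-2-yl]-4-methylpentanal | C=C1C(=O)O[C@H](C[C@@H](C)CCC=O)[C@H]1[C@H]2COC(C)(C)O2 | intermediate
11 | methyl (triphenylphosphoranylidene)acetate | COC(=O)C=P(c1ccccc1)(c1ccccc1)c1ccccc1 | starting material
12 | methyl 2-iodo-2-(triphenylphosphoranylidene)acetate | COC(=O)C(I)=P(c1ccccc1)(c1ccccc1)c1ccccc1 | intermediate (not isolated)
13 | methyl (2Z,6S)-7-[(2R,3S)-3-[(4S)-2,2-dimethyl-1,3-dioxolan-4-yl]-4-methylidene-5-oxooxolan-2-yl]-2-iodo-6-methylhept-2-enoate | C=C1C(=O)O[C@H](C[C@@H](C)CC/C=C(\I)C(=O)OC)[C@H]1[C@H]2COC(C)(C)O2 | intermediate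
14 | methyl (2Z,6S)-7-[(2R,3R)-3-[(1S)-1,2-dihydroxyethyl]-4-methylidene-5-oxooxolan-2-yl]-2-iodo-6-methylhept-2-enoate | C=C1C(=O)O[C@H](C[C@@H](C)CC/C=C(\I)C(=O)OC)[C@H]1[C@H](O)CO | intermediate
15 | methyl (2Z,6S)-7-[(2R,3R)-3-[(1S)-1-hydroxy-2-(triethylsilyloxy)ethyl]-4-methylidene-5-oxooxolan-2-yl]-2-iodo-6-methylhept-2-enoate | C=C1C(=O)O[C@H](C[C@@H](C)CC/C=C(\I)C(=O)OC)[C@H]1[C@H](O)CO[Si](CC)(CC)CC | intermediate
16 | methyl (2Z,6S)-2-iodo-6-methyl-7-[(2R,3S)-4-methylidene-3-[(1S)-1-(3-methylbutanoyloxy)-2-(triethylsilyloxy)ethyl]-5-oxooxolan-2-yl]hept-2-enoate | C=C1C(=O)O[C@H](C[C@@H](C)CC/C=C(\I)C(=O)OC)[C@H]1[C@H](OC(=O)CC(C)C)CO[Si](CC)(CC)CC | intermediate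
17 | methyl (2Z,6S)-7-[(2R,3S)-3-[(1S)-2-hydroxy-1-(3-methylbutanoyloxy)ethyl]-4-methylidene-5-oxooxolan-2-yl]-2-iodo-6-methylhept-2-enoate | C=C1C(=O)O[C@H](C[C@@H](C)CC/C=C(\I)C(=O)OC)[C@H]1[C@H](OC(=O)CC(C)C)CO | intermediate
18 | methyl (2Z,6S)-2-iodo-6-methyl-7-[(2R,3S)-4-methylidene-3-[(1S)-1-(3-methylbutanoyloxy)-2-oxoethyl]-5-oxooxolan-2-yl]hept-2-enoate | C=C1C(=O)O[C@H](C[C@@H](C)CC/C=C(\I)C(=O)OC)[C@H]1[C@H](OC(=O)CC(C)C)C=O | intermediate
19 | methyl (3aS,4S,5S,6E,10S,11aR)-5-hydroxy-10-methyl-3-methylidene-4-[(3-methylbutanoyl)oxy]-2-oxo-2,3,3a,4,5,8,9,10,11,11a-decahydrocyclodeca[b]furan-6-carboxylate | C=C1C(=O)O[C@@H]2C[C@@H](C)CC/C=C(/C(=O)OC)[C@H](O)[C@@H](OC(=O)CC(C)C)[C@@H]12 | target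

Total step count: 13. Longest linear sequence: 13 steps (1 to 19); 5 and 11 enter at steps 3 and 7.

Steps most likely to fail

Step 3. The allylic dioxolane stereocentre may discriminate the two faces of the allyl unit poorly or in the opposite sense, so that C7 is set wrongly relative to C8; there is no direct precedent for this facial sense. The fallback runs the same chemistry in the C8-epimeric series and inverts C8 when the ester is introduced. It sets out from 2 and 5. (S)-Glyceraldehyde acetonide F1 and 2 (DABCO) would give the Morita–Baylis–Hillman alcohol F2, and NBS/Me2S the (Z)-bromide F3. If the allyl unit is attacked anti to the dioxolane C–O bond, F3 and 5 (In, THF/H2O) would give the 6,7-syn adduct F4, with C6 and C7 as in 6 and C8 epimeric. Mesylation would give F5, and LiOH would give, through the lithium carboxylate F6, the 8-epi lactone F7. Ozonolysis would give the aldehyde F8, olefination with 12 the iodo enoate F9, acetonide hydrolysis the diol F10 and silylation the primary silyl ether F11. Mitsunobu esterification of F11 with 3-methylbutanoic acid (PPh3, DIAD, toluene) would install the ester with inversion at C8 and come back to the route at 16.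

Step 13. Ligand control may not overcome the substrate's preference at C9, and intermolecular coupling competes at any practical concentration. The fallback sets the carbinol by ketone reduction and sets out from 18. Coupling without the chiral ligand (CrCl2, NiCl2 cat., DMSO, high dilution) should give mainly the 9-epimeric macrocycle F12. Dess–Martin oxidation would give the C9 ketone F13, and Corey–Bakshi–Shibata reduction (2-methyl-CBS-oxazaborolidine antipode selected for 9S, catecholborane, toluene, −78 °C) would set C9 by reagent control and come back to the route at 19.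

Step 5. E2 elimination of the mesylate towards the conjugated diene acid may compete with ring closure. The fallback activates the alcohol in the presence of the free acid and sets out from 6. Saponification (LiOH, THF/H2O, then careful acidification at 0 °C) would give the hydroxy acid F14, and Mitsunobu lactonisation (PPh3, DIAD, toluene, 0 °C, slow addition) would close the lactone with inversion at C6 and come back to the route at 9.

Further compounds
F1 | step 3 | (S)-2,2-dimethyl-1,3-dioxolane-4-carbaldehyde | O=C[C@@H]1COC(C)(C)O1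
F2 | step 3 | methyl 2-{[(4S)-2,2-dimethyl-1,3-dioxolan-4-yl](hydroxy)methyl}prop-2-enoate, both carbinol epimers | C=C(C(=O)OC)C(O)[C@@H]1COC(C)(C)O1
F3 | step 3 | methyl (2Z)-2-(bromomethyl)-3-[(4R)-2,2-dimethyl-1,3-dioxolan-4-yl]prop-2-enoate | BrC/C(C(=O)OC)=C\[C@@H]1COC(C)(C)O1
F4 | step 3 | methyl (3S,4S,6S)-3-[(4R)-2,2-dimethyl-1,3-dioxolan-4-yl]-4-hydroxy-6,10-dimethyl-2-methylideneundec-9-enoate | C=C(C(=O)OC)[C@@H]([C@@H](O)C[C@@H](C)CCC=C(C)C)[C@@H]1COC(C)(C)O1
F5 | step 3 | methyl (3R,4S,6S)-3-[(4R)-2,2-dimethyl-1,3-dioxolan-4-yl]-4-(methanesulfonyloxy)-6,10-dimethyl-2-methylideneundec-9-enoate | C=C(C(=O)OC)[C@@H]([C@@H](OS(C)(=O)=O)C[C@@H](C)CCC=C(C)C)[C@@H]1COC(C)(C)O1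
F6 | step 3 | lithium (3R,4S,6S)-3-[(4R)-2,2-dimethyl-1,3-dioxolan-4-yl]-4-(methanesulfonyloxy)-6,10-dimethyl-2-methylideneundec-9-enoate | C=C(C(=O)[O-])[C@@H]([C@@H](OS(C)(=O)=O)C[C@@H](C)CCC=C(C)C)[C@@H]1COC(C)(C)O1.[Li+]
F7 | step 3 | (4S,5R)-4-[(4R)-2,2-dimethyl-1,3-dioxolan-4-yl]-5-[(2S)-2,6-dimethylhept-5-en-1-yl]-3-methylideneoxolan-2-one | C=C1C(=O)O[C@H](C[C@@H](C)CCC=C(C)C)[C@H]1[C@@H]2COC(C)(C)O2
F8 | step 3 | (4S)-5-[(2R,3S)-3-[(4R)-2,2-dimethyl-1,3-dioxolan-4-yl]-4-methylidene-5-oxooxolan-2-yl]-4-methylpentanal | C=C1C(=O)O[C@H](C[C@@H](C)CCC=O)[C@H]1[C@@H]2COC(C)(C)O2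
F9 | step 3 | methyl (2Z,6S)-7-[(2R,3S)-3-[(4R)-2,2-dimethyl-1,3-dioxolan-4-yl]-4-methylidene-5-oxooxolan-2-yl]-2-iodo-6-methylhept-2-enoate | C=C1C(=O)O[C@H](C[C@@H](C)CC/C=C(\I)C(=O)OC)[C@H]1[C@@H]2COC(C)(C)O2
F10 | step 3 | methyl (2Z,6S)-7-[(2R,3R)-3-[(1R)-1,2-dihydroxyethyl]-4-methylidene-5-oxooxolan-2-yl]-2-iodo-6-methylhept-2-enoate | C=C1C(=O)O[C@H](C[C@@H](C)CC/C=C(\I)C(=O)OC)[C@H]1[C@@H](O)CO
F11 | step 3 | methyl (2Z,6S)-7-[(2R,3R)-3-[(1R)-1-hydroxy-2-(triethylsilyloxy)ethyl]-4-methylidene-5-oxooxolan-2-yl]-2-iodo-6-methylhept-2-enoate | C=C1C(=O)O[C@H](C[C@@H](C)CC/C=C(\I)C(=O)OC)[C@H]1[C@@H](O)CO[Si](CC)(CC)CC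
F12 | step 13 | methyl (3aS,4S,5R,6E,10S,11aR)-5-hydroxy-10-methyl-3-methylidene-4-[(3-methylbutanoyl)oxy]-2-oxo-2,3,3a,4,5,8,9,10,11,11a-decahydrocyclodeca[b]furan-6-carboxylate | C=C1C(=O)O[C@@H]2C[C@@H](C)CC/C=C(/C(=O)OC)[C@@H](O)[C@@H](OC(=O)CC(C)C)[C@@H]12
F13 | step 13 | methyl (3aS,4S,6E,10S,11aR)-10-methyl-3-methylidene-4-[(3-methylbutanoyl)oxy]-2,5-dioxo-2,3,3a,4,5,8,9,10,11,11a-decahydrocyclodeca[b]furan-6-carboxylate | C=C1C(=O)O[C@@H]2C[C@@H](C)CC/C=C(/C(=O)OC)C(=O)[C@@H](OC(=O)CC(C)C)[C@@H]12
F14 | step 5 | (3S,4S,6S)-3-[(4S)-2,2-dimethyl-1,3-dioxolan-4-yl]-4-hydroxy-6,10-dimethyl-2-methylideneundec-9-enoic acid | C=C(C(=O)O)[C@@H]([C@@H](O)C[C@@H](C)CCC=C(C)C)[C@H]1COC(C)(C)O1
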